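Plan (eudesmane numbering: ring A = C1–C5 + C10, ring B = C5–C10, C14 on C10, C15 on C4, isopropyl on C7)
1. Late cuts: the 3α,4β-diol goes back to a 3α,4α-epoxide, then to the C3=C4 alkene; the benzoate and 6β-OH go back to a C6 ketone; H at C2 and C5 goes back to eudesma-2,4-dien-6-one 11.
2. Central cut: C2–C3 and C5–C10 of 11 are cut together. This opens both rings and leaves the acyclic chain 9.
3. Enabling feature: in ring A, C3–C4–C5 hangs on the C6 oxygen and faces C10–C1–C2. With C6 as ketone and C4=C5 as its enone, C5 (α) and C3 (γ) are the two ends of one dienolate. C10 (β) and C2 (C=O) are the two ends of a β-methyl enal, so the 1,3/1,3 match allows a [3+3] closure. A phosphonate on C3 acidifies the dienolate and leaves in the same event together with the C2 oxygen.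
4. Chain assembly (forward): C7–C8 (organocatalytic Michael), then C5–C6 and C1–C10 (double vinyl addition), then C4=C5 (cross-metathesis). Ring B closes first and ring A directly after it in the same flask.
5. Stereochemistry: C7 comes from the amine catalyst and C10 from C7 in the key step. C5 and C6 come from the axial C10 methyl (α-face protonation, α-face hydride). C3 and C4 come from α-epoxidation and inversion at C4.

Key step: step 5

Remark: α/β follow the usual eudesmane drawing (C10 methyl = β). The enal of 7 and 9 is drawn as the E isomer, and any Z isomer may be carried along because C10 becomes sp3 in step 5.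

Step 1
Reactants: 1 3-methylbutanal, 2 but-3-en-2-one
Product: 3 (2S)-5-oxo-2-(propan-2-yl)hexanal
Conditions: (S)-2-[methoxy(diphenyl)methyl]pyrrolidine (5 mol %), ethyl 3,4-dihydroxybenzoate (20 mol %), neat, 4 °C
Reagents that add atoms: none
Why: Enamine-catalysed asymmetric Michael addition of an aldehyde to an enone, in which the E-enamine of 1 is screened on one face by the diphenyl(methoxy)methyl group, so that 2 should add to the open face and set C7 as S.

Step 2
Reactants: 3 (2S)-5-oxo-2-(propan-2-yl)hexanal, 4 vinylmagnesium bromide (3 equiv)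
Product: 5 (4S)-7-methyl-4-(propan-2-yl)nona-1,8-diene-3,7-diol (epimers at both carbinol carbons)
Conditions: LaCl3·2LiCl (30 mol %), THF, −78 to 0 °C; aq NH4Cl
Reagents that add atoms: none
Why: Lanthanide-assisted double Grignard 1,2-addition to aldehyde and ketone should outrun enolisation, so C7 is kept, and both new carbinol centres are erased in step 3, so their configuration does not matter.

Step 3
Reactants: 5 (4S)-7-methyl-4-(propan-2-yl)nona-1,8-diene-3,7-diol
Product: 7 (2E,6S)-3-methyl-7-oxo-6-(propan-2-yl)nona-2,8-dienal, via hydroxy vinyl ketone 6 (not isolated)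
Conditions: pyridinium chlorochromate [C5H5NH][CrO3Cl] (5 equiv), 4 Å molecular sieves, CH2Cl2, 23 °C
Reagents that add atoms: pyridinium chlorochromate, [O-][Cr](=O)(=O)Cl.c1cc[nH+]cc1
Why: Fast chromate oxidation of the secondary allylic alcohol (giving 6) followed by Babler–Dauben oxidative transposition of the tertiary vinyl carbinol ([3,3]-shift of its chromate ester to C2, then oxidation, so that the aldehyde oxygen comes from the chromate) should install both carbonyl groups in one flask without touching C7, the E enal being favoured on steric grounds.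

Step 4
Reactants: 7 (2E,6S)-3-methyl-7-oxo-6-(propan-2-yl)nona-2,8-dienal, 8 diethyl (2-methylprop-2-en-1-yl)phosphonate (4 equiv)
Product: 9 diethyl [(2E,5S,8E)-2,8-dimethyl-4,10-dioxo-5-(propan-2-yl)deca-2,8-dien-1-yl]phosphonate
Conditions: second-generation Hoveyda–Grubbs catalyst RuCl2(H2IMes)(=CH-C6H4-2-O-i-Pr) (5 mol %), CH2Cl2, 40 °C
Reagents that add atoms: none
Why: Olefin cross-metathesis of an electron-poor monosubstituted alkene with an excess of a 1,1-disubstituted alkene is a selective pairing, the trisubstituted formyl-conjugated C10=C1 alkene should stay a spectator, and the geometry of the new C4=C5 bond is of no consequence because it is lost in the anion of step 5.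

Step 5
Reactants: 9 diethyl [(2E,5S,8E)-2,8-dimethyl-4,10-dioxo-5-(propan-2-yl)deca-2,8-dien-1-yl]phosphonate
Product: 11 (2S,4aS)-4a,8-dimethyl-2-(propan-2-yl)-3,4,4a,5-tetrahydronaphthalen-1(2H)-one (eudesma-2,4-dien-6-one), via monocyclic Michael adduct 10 (not isolated)
Conditions: KOt-Bu (1.0 equiv), THF, 0.001 M, −20 to 40 °C; then 0.1 M HCl
Reagents that add atoms: none
Why: Proposed new method: deprotonation of the C3 methylene of 9 (acidified by P=O and by the vinylogous C6 ketone) gives a delocalised anion whose C5 end adds to C10 of the β-methyl enal (Michael addition, ring B, 6-(enolendo)-exo-trig); proton transfer through t-BuOH then regenerates the phosphonate anion of 10, whose C3 end attacks the C2 aldehyde (6-exo-trig) and loses diethyl phosphate (Horner–Wadsworth–Emmons olefination, ring A, necessarily cis C2=C3). The closest known reaction type is the intermolecular [3+3] cyclohexadiene annulation of allylidenephosphoranes or 4-phosphonocrotonates with α,β-unsaturated carbonyl compounds (Michael addition, then intramolecular Wittig or Horner–Wadsworth–Emmons closure); new here are the doubly intramolecular setting and a β,β-disubstituted enal that ends as a quaternary carbon. C10 is the only new stereocentre (C5 becomes sp2): the Michael step should be reversible because it expels a stabilised anion, whereas phosphate loss is not, so the outcome is decided in the ring A closure, where C4 lies in the plane of C5 and only an equatorial C1 arm can reach C3, which forces the C10 methyl axial and lets the C7 isopropyl stay equatorial only in the 7,10-cis (natural) series. Site selectivity is secured by the tether, since C3 to C10 or C5 to C2 would give eight-membered rings and direct C3 to C2 olefination a ten-membered ring holding E alkenes, so C5 to C10 is the only fast closure. Intermolecular olefination of the aldehyde, the normal reaction of such anions, is held back by the high dilution, and C7 should not epimerise because no base stronger than the stabilised anion is present.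

Step 6
Reactants: 11 eudesma-2,4-dien-6-one
Product: 13 5αH-eudesm-3-en-6-one (trans-fused), via lithium dienolate 12 (not isolated)
Conditions: Li (2.2 equiv), t-BuOH (1 equiv), NH3(l)/THF, −78 °C; then solid NH4Cl
Reagents that add atoms: none
Why: Dissolving-metal (Birch-type) reduction of a linear dienone puts two electrons and one proton on the terminus C2 to give extended dienolate 12, which should be protonated kinetically at its α-carbon C5 from the α face, opposite to the adjacent axial C10 methyl, giving the trans-fused β,γ-enone.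

Step 7
Reactants: 13 5αH-eudesm-3-en-6-one
Product: 14 5αH-eudesm-3-en-6β-ol
Conditions: LiAlH4, Et2O, −78 to 0 °C; H2O work-up
Reagents that add atoms: none
Why: Hydride reduction of a hindered cyclohexanone in which the β face of C6 is closed by the 1,3-diaxial C10 methyl, so that hydride should arrive from the α face and give the axial 6β-alcohol before the β,γ-enone can conjugate.

Step 8
Reactants: 14 5αH-eudesm-3-en-6β-ol
Product: 15 5αH-eudesm-3-en-6β-yl benzoate
Conditions: BzCl (3 equiv), DMAP (20 mol %), pyridine, 60 °C
Reagents that add atoms: benzoyl chloride, O=C(Cl)c1ccccc1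
Why: DMAP-catalysed acyl transfer acylates the only hydroxyl group, heating making up for its axial, hindered position, and no stereocentre is touched.

Step 9
Reactants: 15 5αH-eudesm-3-en-6β-yl benzoate
Product: 16 3α,4α-epoxy-5αH-eudesman-6β-yl benzoate
Conditions: mCPBA (1.2 equiv), CH2Cl2, 0 °C
Reagents that add atoms: 3-chloroperoxybenzoic acid, OOC(=O)c1cccc(Cl)c1
Why: Prilezhaev epoxidation of the only alkene, whose β face is screened by the axial C10 methyl and the axial 6β-benzoate, so that oxygen should be delivered to the α face and fix C3–O as α.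

Step 10
Reactants: 16 3α,4α-epoxy-5αH-eudesman-6β-yl benzoate
Product: 18 (1R,2S,4aS,7R,8R,8aS)-7,8-dihydroxy-4a,8-dimethyl-2-(propan-2-yl)decahydronaphthalen-1-yl benzoate (target CNP0187831.1), via bridged dioxanylium ion 17 (not isolated)
Conditions: HClO4 (10 mol %), THF/H2O 4:1, 0 to 23 °C
Reagents that add atoms: water, O
Why: Acid-catalysed trans-diaxial epoxide opening (Fürst–Plattner rule) at the tertiary C4 with neighbouring-group participation, in which the 1,3-diaxial benzoate carbonyl attacks C4 from the β face with inversion to give 17 and water then adds to its cationic carbon, the ortho acid collapsing to the less crowded secondary 6-benzoate and leaving 3α-OH and 4β-OH.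

Compound list
1 | 3-methylbutanal | CC(C)CC=O | starting material
2 | but-3-en-2-one | CC(=O)C=C | starting material
3 | (2S)-5-oxo-2-(propan-2-yl)hexanal | CC(C)[C@@H](C=O)CCC(C)=O | intermediate
4 | vinylmagnesium bromide | C=C[Mg]Br | starting material
5 | (4S)-7-methyl-4-(propan-2-yl)nona-1,8-diene-3,7-diol, epimers at C3 and C7 of the chain | CC(C)[C@@H](C(O)C=C)CCC(C)(O)C=C | intermediate
6 | (4S)-7-hydroxy-7-methyl-4-(propan-2-yl)nona-1,8-dien-3-one | CC(C)[C@@H](C(=O)C=C)CCC(C)(O)C=C | intermediate
7 | (2E,6S)-3-methyl-7-oxo-6-(propan-2-yl)nona-2,8-dienal | CC(C)[C@@H](C(=O)C=C)CC/C(C)=C/C=O | intermediate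
8 | diethyl (2-methylprop-2-en-1-yl)phosphonate | C=C(C)CP(=O)(OCC)OCC | starting material
9 | diethyl [(2E,5S,8E)-2,8-dimethyl-4,10-dioxo-5-(propan-2-yl)deca-2,8-dien-1-yl]phosphonate | CC(C)[C@@H](C(=O)/C=C(\C)CP(=O)(OCC)OCC)CC/C(C)=C/C=O | intermediate
10 | (3S,6S)-2-[1-(diethoxyphosphoryl)prop-1-en-2-yl]-3-methyl-3-(2-oxoethyl)-6-(propan-2-yl)cyclohexan-1-one, C2 of the ring epimerisable | CC(C)[C@@H]1CC[C@@](C)(CC=O)C(C(C)=CP(=O)(OCC)OCC)C1=O | intermediate
11 | eudesma-2,4-dien-6-one, 7β-isopropyl, 10β-methyl | CC(C)[C@@H]1CC[C@@]2(C)CC=CC(C)=C2C1=O | intermediate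
12 | lithium eudesma-3,5-dien-6-olate | CC(C)[C@@H]1CC[C@@]2(C)CCC=C(C)C2=C1[O-].[Li+] | intermediate
13 | 5αH-eudesm-3-en-6-one, trans-fused | CC(C)[C@@H]1CC[C@@]2(C)CCC=C(C)[C@@H]2C1=O | intermediate
14 | 5αH-eudesm-3-en-6β-ol, axial OH | CC(C)[C@@H]1CC[C@@]2(C)CCC=C(C)[C@@H]2[C@@H]1O | intermediate
15 | 5αH-eudesm-3-en-6β-yl benzoate | CC(C)[C@@H]1CC[C@@]2(C)CCC=C(C)[C@@H]2[C@@H]1OC(=O)c1ccccc1 | intermediate
16 | 3α,4α-epoxy-5αH-eudesman-6β-yl benzoate | CC(C)[C@@H]1CC[C@@]2(C)CC[C@H]3O[C@@]3(C)[C@@H]2[C@@H]1OC(=O)c1ccccc1 | intermediate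
17 | 2-phenyl-1,3-dioxan-2-ylium ion bridging O4β and O6β, 3α-OH free, perchlorate | CC(C)[C@@H]1CC[C@@]2(C)CC[C@@H](O)[C@]3(C)OC(c4ccccc4)=[O+][C@H]1[C@H]23.[O-]Cl(=O)(=O)=O | intermediate
18 | (3R,4R,5S,6R,7S,10S)-6-benzoyloxyeudesmane-3,4-diol (3α-OH, 4β-OH, 4α-Me, 5α-H, 6β-OBz, 7β-isopropyl, 10β-Me) | CC(C)[C@@H]1CC[C@@]2(C)CC[C@@H](O)[C@](C)(O)[C@@H]2[C@@H]1OC(=O)c1ccccc1 | target

Total step count: 10. Longest linear sequence: 10 steps (1 and 2 to 18).

Steps most likely to fail

Step 5. Intermolecular olefination of the aldehyde may outrun the hindered Michael closure. The reversible Michael step may also fall back to open chain, or the control of C10 by C7 may be weak. The fallback sets out from 3 and comes back at 13, making the two bonds one at a time by known reactions.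
- LiOH-mediated intramolecular aldol condensation of 3 gives (S)-4-isopropylcyclohex-2-en-1-one F1.
- [3-(2-Methyl-1,3-dioxolan-2-yl)propyl]magnesium chloride F2, made from commercial 2-(3-chloropropyl)-2-methyl-1,3-dioxolane and Mg, adds 1,2 to give the tertiary allylic alcohol F3.
- Babler–Dauben oxidation with pyridinium chlorochromate transposes F3 to the 3-substituted 6-isopropylcyclohex-2-en-1-one F4.
- Axial conjugate addition of Me2CuLi sets the quaternary C10 with methyl cis to isopropyl in the ketal ketone F5.
- Aqueous HCl frees the diketone F6, and KOH in MeOH closes ring A by aldol condensation to eudesm-4-en-6-one F7.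
- KOt-Bu in t-BuOH forms the extended potassium dienolate F8, and kinetic protonation with aqueous acetic acid gives 13.

Step 6. Possible failures are over-reduction, protonation of the dienolate at C3 instead of C5, conjugation of the β,γ-enone during work-up, or poor facial selectivity at C5. The fallback sets out from 11 and comes back at 15 without ever passing through an enolisable β,γ-enone.
- i-Bu2AlH reduces the ketone from the α face to eudesma-2,4-dien-6β-ol F9.
- Benzoylation (BzCl, DMAP, pyridine) gives eudesma-2,4-dien-6β-yl benzoate F10.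
- 1,4-Hydrogenation of the s-cis ring A diene with (η6-naphthalene)Cr(CO)3 and H2 in THF should add both hydrogens to C2 and C5 from the open α face and leave the C3=C4 alkene of 15.

Step 4. The hindered 1,1-disubstituted partner may couple sluggishly. Ring-closing metathesis of the vinyl ketone onto the C10=C1 alkene, or polymerisation of the vinyl ketone, may compete. The fallback sets out from 3 and comes back at 9 without metathesis.
- Commercial prop-2-yn-1-ol is carboaluminated (Me3Al, Cp2ZrCl2, then I2) to (E)-3-iodo-2-methylprop-2-en-1-ol F11.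
- P(OEt)3 with ZnI2 converts it into diethyl [(E)-3-iodo-2-methylprop-2-en-1-yl]phosphonate F12.
- Nozaki–Hiyama–Kishi coupling (CrCl2, NiCl2 catalyst, DMF) with the aldehyde of 3, the ketone staying inert, gives the hydroxy ketone F13.
- Vinylmagnesium bromide with LaCl3·2LiCl adds to the methyl ketone to give the diol F14.
- Pyridinium chlorochromate, as in step 3, oxidises and transposes F14 to 9.

Further compounds
F1 | step 5 | (S)-4-isopropylcyclohex-2-en-1-one | CC(C)[C@@H]1CCC(=O)C=C1
F2 | step 5 | [3-(2-methyl-1,3-dioxolan-2-yl)propyl]magnesium chloride | CC1(CCC[Mg]Cl)OCCO1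
F3 | step 5 | (4S)-4-isopropyl-1-[3-(2-methyl-1,3-dioxolan-2-yl)propyl]cyclohex-2-en-1-ol, epimers at C1 | CC(C)[C@@H]1CCC(O)(CCCC2(C)OCCO2)C=C1
F4 | step 5 | (6S)-6-isopropyl-3-[3-(2-methyl-1,3-dioxolan-2-yl)propyl]cyclohex-2-en-1-one | CC(C)[C@@H]1CCC(CCCC2(C)OCCO2)=CC1=O
F5 | step 5 | 6-isopropyl-3-methyl-3-[3-(2-methyl-1,3-dioxolan-2-yl)propyl]cyclohexan-1-one, methyl cis to isopropyl | CC(C)[C@@H]1CC[C@@](C)(CCCC2(C)OCCO2)CC1=O
F6 | step 5 | 6-isopropyl-3-methyl-3-(4-oxopentyl)cyclohexan-1-one, methyl cis to isopropyl | CC(C)[C@@H]1CC[C@@](C)(CCCC(C)=O)CC1=O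
F7 | step 5 | eudesm-4-en-6-one | CC(C)[C@@H]1CC[C@@]2(C)CCCC(C)=C2C1=O
F8 | step 5 | potassium eudesma-3,5-dien-6-olate | CC(C)[C@@H]1CC[C@@]2(C)CCC=C(C)C2=C1[O-].[K+]
F9 | step 6 | eudesma-2,4-dien-6β-ol | CC(C)[C@@H]1CC[C@@]2(C)CC=CC(C)=C2[C@@H]1O
F10 | step 6 | eudesma-2,4-dien-6β-yl benzoate | CC(C)[C@@H]1CC[C@@]2(C)CC=CC(C)=C2[C@@H]1OC(=O)c1ccccc1
F11 | step 4 | (E)-3-iodo-2-methylprop-2-en-1-ol | OC/C(C)=C/I
F12 | step 4 | diethyl [(E)-3-iodo-2-methylprop-2-en-1-yl]phosphonate | CCOP(=O)(C/C(C)=C/I)OCC
F13 | step 4 | diethyl [(2E,5S)-4-hydroxy-2-methyl-8-oxo-5-(propan-2-yl)non-2-en-1-yl]phosphonate | CC(C)[C@@H](C(O)/C=C(\C)CP(=O)(OCC)OCC)CCC(C)=O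
F14 | step 4 | diethyl [(2E,5S)-4,8-dihydroxy-2,8-dimethyl-5-(propan-2-yl)deca-2,9-dien-1-yl]phosphonate | CC(C)[C@@H](C(O)/C=C(\C)CP(=O)(OCC)OCC)CCC(C)(O)C=C
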